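**Assumption:** the sense of induction in the phosphoric-acid crotylboration is taken from the benzaldehyde precedent as I recall it ((R)-TRIP gives the 1R carbinol), so (S)-TRIP is specified; confirm on compound 4 (Mosher ester or rotation) and switch catalyst enantiomer if it is reversed.

## Retrosynthetic overview

1. Target 13 ⇐ lipase-catalysed chemoselective O-acetylation of triol 12 (one primary OH in the presence of two free phenols).
2. Triol 12 ⇐ acid 11 ⇐ all-trans lactone 10, by one hydrogenolysis that cleaves the benzylic lactone C5–O bond (revealing the syringyl CH2) and both benzyl ethers.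
3. Lactone 10 ⇐ anti-selective enolate alkylation of γ-aryl-β-methyl lactone 6 with benzylic bromide 9; "3,4-trans" on this ring corresponds to the target's relative configuration.
4. Lactone 6 ⇐ hydroboration and oxidative lactonisation of anti-homoallylic alcohol 4 ⇐ chiral phosphoric acid-catalysed crotylboration of aldehyde 2 (first stereocentres).
5. Rings: the target has no non-aromatic ring; the only ring made is the temporary γ-butyrolactone (formed in step 4, opened in step 8).

## Route

**Step 1**
Reactants: 1, syringaldehyde
Product: 2, 4-(benzyloxy)-3,5-dimethoxybenzaldehyde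
Conditions: BnBr, K2CO3, DMF, 60 °C
Reagents that add atoms: benzyl bromide, BrCc1ccccc1
Why: Williamson etherification of the phenoxide gives a phenol protecting group that survives base, borane, oxidant and enolate chemistry and is removed later by hydrogenolysis.

**Step 2**
Reactants: 2, 4-(benzyloxy)-3,5-dimethoxybenzaldehyde; 3, (E)-crotylboronic acid pinacol ester
Product: 4, (1S,2S)-1-[4-(benzyloxy)-3,5-dimethoxyphenyl]-2-methylbut-3-en-1-ol (anti)
Conditions: (S)-TRIP (5 mol%), 4 Å MS, toluene, −30 °C → rt; aqueous work-up
Reagents that add atoms: none beyond 3 (its crotyl unit; the Bpin group is lost on work-up)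
Why: Chiral Brønsted acid-catalysed crotylboration (Antilla type) through a closed chair transition state, so the E-boronate gives the anti product and the catalyst directs Si-face attack, setting C1 (S) and the methyl-bearing C2 (S) together.

**Step 3**
Reactants: 4, the anti-homoallylic alcohol
Product: 5, (1S,2S)-1-[4-(benzyloxy)-3,5-dimethoxyphenyl]-2-methylbutane-1,4-diol
Conditions: 9-BBN (2.5 equiv), THF, 0 °C → rt; then NaOH, H2O2, 0 °C → rt
Reagents that add atoms: hydrogen peroxide, OO (oxygen of the new primary OH)
Why: Anti-Markovnikov hydroboration–oxidation of the terminal vinyl group; no stereocentre is touched.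

**Step 4**
Reactants: 5, the 1,4-diol
Product: 6, (4S,5S)-5-[4-(benzyloxy)-3,5-dimethoxyphenyl]-4-methyldihydrofuran-2(3H)-one (4,5-trans)
Conditions: TEMPO (0.2 equiv), PhI(OAc)2 (3 equiv), CH2Cl2, rt; recrystallise or chromatograph to remove any cis-lactone
Reagents that add atoms: none
Why: TEMPO/BAIB oxidative lactonisation: the primary alcohol is oxidised first, the aldehyde closes to the lactol with the benzylic OH, and the lactol is oxidised to the lactone with both stereocentres retained.

**Step 5**
Reactants: 7, 4-(benzyloxy)-3-methoxybenzaldehyde (O-benzylvanillin)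
Product: 8, [4-(benzyloxy)-3-methoxyphenyl]methanol
Conditions: NaBH4, MeOH/THF, 0 °C
Reagents that add atoms: none
Why: Borohydride reduction of an aryl aldehyde.

**Step 6**
Reactants: 8, the benzylic alcohol
Product: 9, 4-(benzyloxy)-3-methoxybenzyl bromide
Conditions: PBr3, Et2O, 0 °C; use directly
Reagents that add atoms: phosphorus tribromide, BrP(Br)Br
Why: Standard conversion of an activated benzylic alcohol into the bromide.

**Step 7**
Reactants: 6, the trans-lactone; 9, the benzylic bromide
Product: 10, (3S,4S,5S)-3-[4-(benzyloxy)-3-methoxybenzyl]-5-[4-(benzyloxy)-3,5-dimethoxyphenyl]-4-methyldihydrofuran-2(3H)-one (3,4-trans, 4,5-trans)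
Conditions: LiHMDS (1.1 equiv), THF, −78 °C; then 9, DMPU, −78 → −40 °C
Reagents that add atoms: none beyond 9
Why: SN2 alkylation of the lactone lithium enolate, with the electrophile entering anti to the adjacent C4 methyl group to set C3 (S), trans to the methyl.

**Step 8**
Reactants: 10, the all-trans lactone
Product: 11, (2S,3R)-2-(4-hydroxy-3-methoxybenzyl)-4-(4-hydroxy-3,5-dimethoxyphenyl)-3-methylbutanoic acid
Conditions: H2 (3 atm), Pd(OH)2/C, EtOAc–AcOH, rt → 40 °C (no strong acid)
Reagents that add atoms: none
Why: Catalytic hydrogenolysis cleaves the benzylic lactone C5–O bond and both benzyl ethers; C5 becomes CH2 (its stereocentre is erased) while C2 and C3 of the acid are not involved.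

**Step 9**
Reactants: 11, the diphenolic acid
Product: 12, (2S,3R)-2-(4-hydroxy-3-methoxybenzyl)-4-(4-hydroxy-3,5-dimethoxyphenyl)-3-methylbutan-1-ol
Conditions: BH3·THF (5 equiv), THF, 0 °C → rt; MeOH quench, dilute aqueous acid work-up
Reagents that add atoms: none
Why: Chemoselective borane reduction of the carboxylic acid under non-basic conditions, so the α-stereocentre does not epimerise; the phenols are regenerated on work-up.

**Step 10**
Reactants: 12, the triol
Product: 13, (2S,3R)-2-(4-hydroxy-3-methoxybenzyl)-4-(4-hydroxy-3,5-dimethoxyphenyl)-3-methylbutyl acetate (target)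
Conditions: immobilised Candida antarctica lipase B (Novozym 435), vinyl acetate (5 equiv), THF–MTBE, 40 °C; filter off the enzyme
Reagents that add atoms: vinyl acetate, C=COC(C)=O
Why: Lipase-catalysed irreversible transesterification; the acyl-enzyme acetylates the primary aliphatic alcohol and leaves both phenols free (as with lipase acylation of secoisolariciresinol-type lignans).

## Compound list

1 | syringaldehyde (4-hydroxy-3,5-dimethoxybenzaldehyde) | COc1cc(C=O)cc(OC)c1O | starting material
2 | 4-(benzyloxy)-3,5-dimethoxybenzaldehyde | COc1cc(C=O)cc(OC)c1OCc1ccccc1 | intermediate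
3 | (E)-crotylboronic acid pinacol ester | C/C=C/CB1OC(C)(C)C(C)(C)O1 | starting material
4 | (1S,2S)-1-[4-(benzyloxy)-3,5-dimethoxyphenyl]-2-methylbut-3-en-1-ol | C=C[C@H](C)[C@H](O)c1cc(OC)c(OCc2ccccc2)c(OC)c1 | intermediate
5 | (1S,2S)-1-[4-(benzyloxy)-3,5-dimethoxyphenyl]-2-methylbutane-1,4-diol | OCC[C@H](C)[C@H](O)c1cc(OC)c(OCc2ccccc2)c(OC)c1 | intermediate
6 | (4S,5S)-5-[4-(benzyloxy)-3,5-dimethoxyphenyl]-4-methyldihydrofuran-2(3H)-one | O=C1C[C@H](C)[C@@H](c2cc(OC)c(OCc3ccccc3)c(OC)c2)O1 | intermediate
7 | 4-(benzyloxy)-3-methoxybenzaldehyde | COc1cc(C=O)ccc1OCc1ccccc1 | starting material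
8 | [4-(benzyloxy)-3-methoxyphenyl]methanol | COc1cc(CO)ccc1OCc1ccccc1 | intermediate
9 | 4-(benzyloxy)-3-methoxybenzyl bromide | COc1cc(CBr)ccc1OCc1ccccc1 | intermediate
10 | (3S,4S,5S)-3-[4-(benzyloxy)-3-methoxybenzyl]-5-[4-(benzyloxy)-3,5-dimethoxyphenyl]-4-methyldihydrofuran-2(3H)-one | COc1cc(C[C@@H]2C(=O)O[C@H](c3cc(OC)c(OCc4ccccc4)c(OC)c3)[C@H]2C)ccc1OCc1ccccc1 | intermediate
11 | (2S,3R)-2-(4-hydroxy-3-methoxybenzyl)-4-(4-hydroxy-3,5-dimethoxyphenyl)-3-methylbutanoic acid | COc1cc(C[C@H](C(=O)O)[C@H](C)Cc2cc(OC)c(O)c(OC)c2)ccc1O | intermediate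
12 | (2S,3R)-2-(4-hydroxy-3-methoxybenzyl)-4-(4-hydroxy-3,5-dimethoxyphenyl)-3-methylbutan-1-ol | COc1cc(C[C@H](CO)[C@H](C)Cc2cc(OC)c(O)c(OC)c2)ccc1O | intermediate
13 | (2S,3R)-2-(4-hydroxy-3-methoxybenzyl)-4-(4-hydroxy-3,5-dimethoxyphenyl)-3-methylbutyl acetate (CID53359578) | COc1cc(C[C@H](COC(C)=O)[C@H](C)Cc2cc(OC)c(O)c(OC)c2)ccc1O | target

## Summary

Total steps: 10. Longest linear sequence: 8 (steps 1 → 2 → 3 → 4 → 7 → 8 → 9 → 10); steps 5–6 are a two-step side branch.

Steps most likely to fail, each with a fallback that changes the approach: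

1. **Step 2 (asymmetric crotylboration of an electron-rich, hindered aldehyde; ee, anti:syn ratio and rate).** Any syn isomer carries the opposite methyl configuration into the target, so it must be removed at lactone 6. Fallback: make 4 by Krische-type Ru-catalysed transfer-hydrogenative anti-crotylation using butadiene as the achiral C4 partner, with the benzylic alcohol of 2 as substrate; this uses a catalytically generated crotyl-metal nucleophile instead of a preformed boronate.
2. **Step 7 (C3 diastereoselectivity and over-alkylation with a labile benzylic bromide).** Fallback: replace the SN2 alkylation by an aldol addition of the enolate of 6 to aldehyde 7. The extra benzylic hydroxyl is then removed in the same hydrogenolysis as step 8, and a poor C3 ratio can be corrected by base equilibration (DBU) to the 3,4-trans lactone, which should be the more stable epimer.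
3. **Step 8 (benzylic lactone C–O hydrogenolysis).** It may be sluggish, or under acidic conditions may ionise and eliminate to a styrene, which would scramble the methyl stereocentre. Fallback: dissolving-metal reductive cleavage (Li, NH3/THF, −78 °C), a single-electron pathway via the benzylic anion that cannot form the alkene and also removes both benzyl ethers, giving the same acid 11.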